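**Retrosynthetic overview**
1. Feature: ring B contains one carbon, C4, that bears only hydrogen. It sits between C3 and the ring-fusion carbon C4a, and C4a lies para to the C7 oxygen of ring A. Removing C4 contracts ring B to a trans-2,3-disubstituted indan-1-one whose carbonyl carbon is C3 and whose aryl terminus is electron-rich.
2. Endgame: the C3 formyl group comes from the C3=C4 enol triflate of a 2-tetralone by reductive carbonylation, followed by desilylation at C9–O and debenzylation at C7–O.
3. Key disconnection: C3–C4 and C4–C4a are made together by inserting the carbon of Me3SiCHN2 into the carbonyl–aryl bond of the indanone under BF3·OEt2.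
4. Indanone: C2–C9 by enolate hydroxymethylation anti to the C1 aryl group. C1–C1' by rhodium-catalysed enantioselective conjugate arylation of an indenone. The five-membered ring by Friedel–Crafts acylation para to benzyloxy.
5. Ring order: ring A (purchased) → five-membered carbocycle → ring B by enlargement. The dimethoxyphenyl ring enters as its boronic acid.

Key step: step 9

Numbering used in the comments: ring B = C1(aryl)–C2(C9H2OH)–C3(CHO)=C4H–C4a–C8a; ring A = C4a, C5, C6, C7(OH), C8(OMe), C8a; C1' = ipso carbon of the dimethoxyphenyl ring. Systematic names carry their own locants. The target SMILES reads as C1 = S, C2 = R, substituents trans.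

Assumption: the sense of induction of (S)-BINAP–rhodium on indenone 12 is taken to be that established for 2-cyclopentenone, which maps onto (S)-14. Should it prove opposite, (R)-BINAP would be used with no other change.

**Step 1**
Reactants: 1 2,3-dihydroxybenzaldehyde
Product: 3 3-benzyloxy-2-hydroxybenzaldehyde, via disodium catecholate 2 (not isolated)
Conditions: NaH (2.1 equiv), THF–DMSO, 0 °C → rt; BnBr (1.0 equiv), rt; aq. HCl
Reagents that add atoms: benzyl bromide, BrCc1ccccc1
Why: Williamson etherification of the dianion, in which the 2-oxide is delocalised into and chelated by the formyl group, so the more nucleophilic 3-oxide should take up the single equivalent of benzyl bromide.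

**Step 2**
Reactants: 3 3-benzyloxy-2-hydroxybenzaldehyde
Product: 4 3-benzyloxy-2-methoxybenzaldehyde
Conditions: MeI, K2CO3, DMF, rt
Reagents that add atoms: iodomethane, CI
Why: Williamson O-methylation of the only remaining phenol in a dipolar aprotic solvent fixes the C8-OMe/C7-OBn pattern unambiguously.

**Step 3**
Reactants: 4 3-benzyloxy-2-methoxybenzaldehyde; 5 Meldrum's acid
Product: 8 3-(3-benzyloxy-2-methoxyphenyl)propanoic acid, via arylidene Meldrum's acid 6 (not isolated), via benzyl Meldrum's acid 7 (not isolated)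
Conditions: HCO2H/Et3N (5:2), rt → 100 °C; aq. HCl
Reagents that add atoms: Meldrum's acid (5), CC1(C)OC(=O)CC(=O)O1
Why: Knoevenagel condensation, conjugate hydride transfer from formate and hydrolysis–decarboxylation run in one pot, and because no hydrogenation metal is present the benzyl ether cannot be hydrogenolysed.

**Step 4**
Reactants: 8 3-(3-benzyloxy-2-methoxyphenyl)propanoic acid
Product: 10 5-benzyloxy-4-methoxy-2,3-dihydro-1H-inden-1-one, via acid chloride 9 (not isolated)
Conditions: (COCl)2, cat. DMF, CH2Cl2, rt; evaporate; (CF3)2CHOH, rt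
Reagents that add atoms: none
Why: Intramolecular Friedel–Crafts acylation of the acid chloride promoted by hydrogen bonding from hexafluoroisopropanol, where the only free position ortho to the chain is para to benzyloxy and the absence of a metal Lewis acid spares the benzyl ether.

**Step 5**
Reactants: 10 5-benzyloxy-4-methoxy-2,3-dihydro-1H-inden-1-one
Product: 12 5-benzyloxy-4-methoxy-1H-inden-1-one, via trimethylsilyl enol ether 11 (not isolated)
Conditions: Me3SiOTf, Et3N, CH2Cl2, 0 °C; then Pd(OAc)2 (10 mol %), O2 (1 atm), DMSO, rt; used promptly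
Reagents that add atoms: none
Why: Saegusa–Ito oxidation, in which divalent palladium takes up the silyl enol ether and β-hydride elimination gives the indenone, avoiding radical bromination that would attack the benzylic CH2 of the ether.

**Step 6**
Reactants: 12 5-benzyloxy-4-methoxy-1H-inden-1-one; 13 (3,4-dimethoxyphenyl)boronic acid
Product: 14 (3S)-5-benzyloxy-3-(3,4-dimethoxyphenyl)-4-methoxy-2,3-dihydro-1H-inden-1-one
Conditions: 13 (2 equiv), [Rh(OH)((S)-binap)]2 (1.5 mol %), dioxane/H2O (10:1), 35 °C
Reagents that add atoms: (3,4-dimethoxyphenyl)boronic acid (13), COc1ccc(B(O)O)cc1OC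
Why: Hayashi–Miyaura asymmetric 1,4-addition, in which the aryl-rhodium species inserts the enone C=C on the face left open by (S)-BINAP and sets C1 as S, and in which a cod-free hydroxo complex is chosen because cod-bound rhodium would run a fast racemic background reaction.

**Step 7**
Reactants: 14 (3S)-5-benzyloxy-3-(3,4-dimethoxyphenyl)-4-methoxy-2,3-dihydro-1H-inden-1-one
Product: 16 (2S,3S)-5-benzyloxy-3-(3,4-dimethoxyphenyl)-2-(hydroxymethyl)-4-methoxy-2,3-dihydro-1H-inden-1-one, via lithium enolate 15 (not isolated)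
Conditions: LiN(i-Pr)2 (1.05 equiv), THF, –78 °C; CH2O (g, from cracked paraformaldehyde), –78 °C; AcOH quench at –78 °C
Reagents that add atoms: formaldehyde, C=O
Why: Aldol addition of the lithium enolate to monomeric formaldehyde should occur on the face opposite the neighbouring aryl group, setting C2 trans to C1, which is also the preferred arrangement at this epimerisable centre.

**Step 8**
Reactants: 16 (2S,3S)-5-benzyloxy-3-(3,4-dimethoxyphenyl)-2-(hydroxymethyl)-4-methoxy-2,3-dihydro-1H-inden-1-one
Product: 17 (2S,3S)-5-benzyloxy-2-[(tert-butyldimethylsilyloxy)methyl]-3-(3,4-dimethoxyphenyl)-4-methoxy-2,3-dihydro-1H-inden-1-one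
Conditions: TBSCl, imidazole, CH2Cl2, 0 °C → rt
Reagents that add atoms: tert-butyldimethylsilyl chloride, CC(C)(C)[Si](C)(C)Cl
Why: Standard silylation of the primary alcohol blocks retro-aldol cleavage and dehydration and gives an ether that tolerates BF3·OEt2 at low temperature.

**Step 9**
Reactants: 17 (2S,3S)-5-benzyloxy-2-[(tert-butyldimethylsilyloxy)methyl]-3-(3,4-dimethoxyphenyl)-4-methoxy-2,3-dihydro-1H-inden-1-one; 18 trimethylsilyldiazomethane
Product: 20 (3S,4S)-6-benzyloxy-3-[(tert-butyldimethylsilyloxy)methyl]-4-(3,4-dimethoxyphenyl)-5-methoxy-3,4-dihydronaphthalen-2(1H)-one, via α-trimethylsilyl ketone 19 (not isolated)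
Conditions: BF3·OEt2 (1.5 equiv), CH2Cl2, –78 °C; Me3SiCHN2 (2 M in hexanes, 1.5 equiv, dropwise), –78 → –20 °C; aq. NaHCO3; wet SiO2, CH2Cl2, rt
Reagents that add atoms: trimethylsilyldiazomethane (18), C[Si](C)(C)C=[N+]=[N-]
Why: BF3 binds the carbonyl oxygen of 17, the diazo carbon of 18 adds to the carbonyl carbon (future C3) to make C3–C4, and in the β-oxido diazonium adduct the aryl carbon C4a moves from C3 to C4 as N2 departs, making C4–C4a and giving α-silyl ketone 19, whose benzylic C–Si bond is hydrolysed on wet silica. The closest known reaction type is the Tiffeneau–Demjanov-type homologation of 1-indanones and 1-tetralones with diazoalkanes under BF3·OEt2 or AlMe3, which delivers 2-tetralones and 2-benzosuberones by aryl migration; the C2 branch makes 17 a more hindered member of that class. Ring B results from a 1,2-shift that widens the existing five-membered carbocycle by one atom, so no chain is cyclised. No lasting stereocentre is created: C1 is remote from the events, the silyl-bearing C4 of 19 ends as CH2, and C2 is not enolised in the cold, base-free medium and in any case holds the trans arrangement expected to be the more stable one. The step needs migration of C4a in preference to C2 and to epoxide closure, which the para C7 benzyloxy group secures by stabilising the phenonium-like transition state and the bulky Me3Si group reinforces by turning away from branched C2, so that C4a stands antiperiplanar to N2. It also needs a single insertion, which the Me3Si group on C4 of 19 secures by shielding the new, more electrophilic ketone until work-up.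

**Step 10**
Reactants: 20 (3S,4S)-6-benzyloxy-3-[(tert-butyldimethylsilyloxy)methyl]-4-(3,4-dimethoxyphenyl)-5-methoxy-3,4-dihydronaphthalen-2(1H)-one
Product: 22 (3S,4S)-6-benzyloxy-3-[(tert-butyldimethylsilyloxy)methyl]-4-(3,4-dimethoxyphenyl)-5-methoxy-3,4-dihydronaphthalen-2-yl trifluoromethanesulfonate, via potassium enolate 21 (not isolated)
Conditions: KN(SiMe3)2 (1.1 equiv), THF, –78 °C; PhNTf2, –78 → 0 °C
Reagents that add atoms: N-phenylbis(trifluoromethanesulfonimide), O=S(=O)(N(c1ccccc1)S(=O)(=O)C(F)(F)F)C(F)(F)F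
Why: Enolate O-triflation, in which the unhindered benzylic C4 hydrogens are removed faster than the tertiary C2 hydrogen and give the aryl-conjugated enolate, so the C3=C4 triflate should form without touching C2 or expelling silyloxide.

**Step 11**
Reactants: 22 (3S,4S)-6-benzyloxy-3-[(tert-butyldimethylsilyloxy)methyl]-4-(3,4-dimethoxyphenyl)-5-methoxy-3,4-dihydronaphthalen-2-yl trifluoromethanesulfonate
Product: 23 (3R,4S)-6-benzyloxy-3-[(tert-butyldimethylsilyloxy)methyl]-4-(3,4-dimethoxyphenyl)-5-methoxy-3,4-dihydronaphthalene-2-carbaldehyde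
Conditions: Pd(OAc)2 (5 mol %), dppp (5 mol %), CO (1 atm), Et3SiH (2 equiv, slow addition), Et3N, DMF, 70 °C
Reagents that add atoms: carbon monoxide, [C-]#[O+]
Why: Palladium-catalysed reductive carbonylation of an enol triflate, that is oxidative addition to zerovalent palladium, CO insertion and hydride transfer from the silane to the acyl-palladium complex, with slow silane addition to hold back direct reduction.

**Step 12**
Reactants: 23 (3R,4S)-6-benzyloxy-3-[(tert-butyldimethylsilyloxy)methyl]-4-(3,4-dimethoxyphenyl)-5-methoxy-3,4-dihydronaphthalene-2-carbaldehyde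
Product: 24 (3R,4S)-6-benzyloxy-4-(3,4-dimethoxyphenyl)-3-(hydroxymethyl)-5-methoxy-3,4-dihydronaphthalene-2-carbaldehyde
Conditions: HF·pyridine, pyridine, THF, 0 °C → rt
Reagents that add atoms: none
Why: Fluoride-driven cleavage of the primary silyl ether in a buffered medium leaves the enal, the benzyl ether and both stereocentres untouched.

**Step 13**
Reactants: 24 (3R,4S)-6-benzyloxy-4-(3,4-dimethoxyphenyl)-3-(hydroxymethyl)-5-methoxy-3,4-dihydronaphthalene-2-carbaldehyde
Product: 25 vitekwangin B, (3R,4S)-4-(3,4-dimethoxyphenyl)-6-hydroxy-3-(hydroxymethyl)-5-methoxy-3,4-dihydronaphthalene-2-carbaldehyde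
Conditions: BCl3 (1 M in CH2Cl2, 3 equiv), C6HMe5 (3 equiv), CH2Cl2, –78 °C; MeOH/CHCl3 quench at –78 °C; aq. work-up under argon
Reagents that add atoms: none
Why: Lewis-acid debenzylation with pentamethylbenzene as a non-coordinating benzyl-cation scavenger cleaves aryl benzyl ethers at –78 °C, where aryl methyl ethers and the enal persist, and it avoids hydrogenolysis, which would saturate C3=C4.

**Compound list**
1 | 2,3-dihydroxybenzaldehyde | O=Cc1cccc(O)c1O | starting material
2 | disodium 3-formylbenzene-1,2-diolate | O=Cc1cccc([O-])c1[O-].[Na+].[Na+] | intermediate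
3 | 3-benzyloxy-2-hydroxybenzaldehyde | O=Cc1cccc(OCc2ccccc2)c1O | intermediate
4 | 3-benzyloxy-2-methoxybenzaldehyde | O=Cc1cccc(OCc2ccccc2)c1OC | intermediate
5 | Meldrum's acid (2,2-dimethyl-1,3-dioxane-4,6-dione) | CC1(C)OC(=O)CC(=O)O1 | starting material
6 | 5-[(3-benzyloxy-2-methoxyphenyl)methylidene]-2,2-dimethyl-1,3-dioxane-4,6-dione | COc1c(C=C2C(=O)OC(C)(C)OC2=O)cccc1OCc1ccccc1 | intermediate
7 | 5-(3-benzyloxy-2-methoxybenzyl)-2,2-dimethyl-1,3-dioxane-4,6-dione | COc1c(CC2C(=O)OC(C)(C)OC2=O)cccc1OCc1ccccc1 | intermediate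
8 | 3-(3-benzyloxy-2-methoxyphenyl)propanoic acid | COc1c(CCC(=O)O)cccc1OCc1ccccc1 | intermediate
9 | 3-(3-benzyloxy-2-methoxyphenyl)propanoyl chloride | COc1c(CCC(=O)Cl)cccc1OCc1ccccc1 | intermediate
10 | 5-benzyloxy-4-methoxy-2,3-dihydro-1H-inden-1-one | COc1c(OCc2ccccc2)ccc2C(=O)CCc12 | intermediate
11 | 6-benzyloxy-7-methoxy-3-(trimethylsilyloxy)-1H-indene | COc1c(OCc2ccccc2)ccc2C(O[Si](C)(C)C)=CCc12 | intermediate
12 | 5-benzyloxy-4-methoxy-1H-inden-1-one | COc1c(OCc2ccccc2)ccc2C(=O)C=Cc12 | intermediate
13 | (3,4-dimethoxyphenyl)boronic acid | COc1ccc(B(O)O)cc1OC | starting material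
14 | (3S)-5-benzyloxy-3-(3,4-dimethoxyphenyl)-4-methoxy-2,3-dihydro-1H-inden-1-one | COc1ccc([C@H]2c3c(ccc(OCc4ccccc4)c3OC)C(=O)C2)cc1OC | intermediate
15 | lithium (1S)-6-benzyloxy-1-(3,4-dimethoxyphenyl)-7-methoxy-1H-inden-3-olate | [Li+].COc1ccc([C@H]2c3c(ccc(OCc4ccccc4)c3OC)C([O-])=C2)cc1OC | intermediate
16 | (2S,3S)-5-benzyloxy-3-(3,4-dimethoxyphenyl)-2-(hydroxymethyl)-4-methoxy-2,3-dihydro-1H-inden-1-one (trans) | COc1ccc([C@H]2c3c(ccc(OCc4ccccc4)c3OC)C(=O)[C@@H]2CO)cc1OC | intermediate
17 | (2S,3S)-5-benzyloxy-2-[(tert-butyldimethylsilyloxy)methyl]-3-(3,4-dimethoxyphenyl)-4-methoxy-2,3-dihydro-1H-inden-1-one (trans) | COc1ccc([C@H]2c3c(ccc(OCc4ccccc4)c3OC)C(=O)[C@@H]2CO[Si](C)(C)C(C)(C)C)cc1OC | intermediate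
18 | trimethylsilyldiazomethane | C[Si](C)(C)C=[N+]=[N-] | starting material
19 | (3S,4S)-6-benzyloxy-3-[(tert-butyldimethylsilyloxy)methyl]-4-(3,4-dimethoxyphenyl)-5-methoxy-1-(trimethylsilyl)-3,4-dihydronaphthalen-2(1H)-one (silyl-bearing carbon undefined) | COc1ccc([C@H]2c3c(ccc(OCc4ccccc4)c3OC)C([Si](C)(C)C)C(=O)[C@@H]2CO[Si](C)(C)C(C)(C)C)cc1OC | intermediate
20 | (3S,4S)-6-benzyloxy-3-[(tert-butyldimethylsilyloxy)methyl]-4-(3,4-dimethoxyphenyl)-5-methoxy-3,4-dihydronaphthalen-2(1H)-one (trans; ketone on C3, CH2 at C4) | COc1ccc([C@H]2c3c(ccc(OCc4ccccc4)c3OC)CC(=O)[C@@H]2CO[Si](C)(C)C(C)(C)C)cc1OC | intermediate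
21 | potassium (3S,4S)-6-benzyloxy-3-[(tert-butyldimethylsilyloxy)methyl]-4-(3,4-dimethoxyphenyl)-5-methoxy-3,4-dihydronaphthalen-2-olate | [K+].COc1ccc([C@H]2c3c(ccc(OCc4ccccc4)c3OC)C=C([O-])[C@@H]2CO[Si](C)(C)C(C)(C)C)cc1OC | intermediate
22 | (3S,4S)-6-benzyloxy-3-[(tert-butyldimethylsilyloxy)methyl]-4-(3,4-dimethoxyphenyl)-5-methoxy-3,4-dihydronaphthalen-2-yl trifluoromethanesulfonate | COc1ccc([C@H]2c3c(ccc(OCc4ccccc4)c3OC)C=C(OS(=O)(=O)C(F)(F)F)[C@@H]2CO[Si](C)(C)C(C)(C)C)cc1OC | intermediate
23 | (3R,4S)-6-benzyloxy-3-[(tert-butyldimethylsilyloxy)methyl]-4-(3,4-dimethoxyphenyl)-5-methoxy-3,4-dihydronaphthalene-2-carbaldehyde | COc1ccc([C@H]2c3c(ccc(OCc4ccccc4)c3OC)C=C(C=O)[C@@H]2CO[Si](C)(C)C(C)(C)C)cc1OC | intermediate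
24 | (3R,4S)-6-benzyloxy-4-(3,4-dimethoxyphenyl)-3-(hydroxymethyl)-5-methoxy-3,4-dihydronaphthalene-2-carbaldehyde | COc1ccc([C@H]2c3c(ccc(OCc4ccccc4)c3OC)C=C(C=O)[C@@H]2CO)cc1OC | intermediate
25 | vitekwangin B, (3R,4S)-4-(3,4-dimethoxyphenyl)-6-hydroxy-3-(hydroxymethyl)-5-methoxy-3,4-dihydronaphthalene-2-carbaldehyde | COc1ccc([C@H]2c3c(ccc(O)c3OC)C=C(C=O)[C@@H]2CO)cc1OC | target

**Total step count:** 13. **Longest linear sequence:** 13 steps (from 1).

**Steps most likely to fail**

Step 9 (key step).
- What may go wrong: addition may be slow, because the carbonyl group is deactivated by the para oxygen and screened by the C2 branch, so Lewis-acid decomposition of 18 takes over. C2 may shift instead of C4a, the adduct may collapse to the spiro-epoxide, or the silyloxy group may be lost by Lewis-acid-induced β-elimination.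
- Fallback: the same C4a shift is triggered from an alkene instead of a diazonium ion. The fallback sets out from 17. Wittig methylenation (Ph3PCH3Br, KN(SiMe3)2, THF, –78 °C → rt) should give (2R,3S)-5-benzyloxy-2-[(tert-butyldimethylsilyloxy)methyl]-3-(3,4-dimethoxyphenyl)-4-methoxy-1-methylidene-2,3-dihydro-1H-indene F1. Treating this with PhI(OH)OTs in 95 % MeOH at rt brings about an oxidative 1,2-aryl migration at trivalent iodine. This is the known Wittig–ring-expansion sequence of 1-indanones and 1-tetralones, and it should come back to the route at 20.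

Step 6.
- What may go wrong: insertion next to the peri methoxy group may be slow, so protodeboronation of 13 and dimerisation of the indenone compete. Facial selectivity on the benzo-fused enone may also be poor.
- Fallback: C–C bond formation and stereocontrol are separated. The fallback sets out from 12. Copper-catalysed conjugate addition of 3,4-(MeO)2C6H3MgBr (CuBr·SMe2, THF, –78 °C) should give racemic 5-benzyloxy-3-(3,4-dimethoxyphenyl)-4-methoxy-2,3-dihydro-1H-inden-1-one F2.
- Kinetic resolution follows by Noyori–Ikariya asymmetric transfer hydrogenation (RuCl[(R,R)-TsDPEN](p-cymene), HCO2H/Et3N, rt, stopped near half conversion), a known resolution of 3-arylindan-1-ones. It should reduce the (R)-ketone anti to its aryl group to (1R,3R)-5-benzyloxy-3-(3,4-dimethoxyphenyl)-4-methoxy-2,3-dihydro-1H-inden-1-ol F3.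
- The (S)-ketone is left untouched, and after chromatographic separation the fallback comes back to the route at 14.

Step 11.
- What may go wrong: hydride may transfer to the vinyl-palladium complex before CO is taken up, losing the triflate without formylation. CO insertion may be slow beside the branched C2, or the silane may over-reduce the enal.
- Fallback: carbonylation and hydride delivery are uncoupled. The fallback sets out from 22. Methoxycarbonylation (Pd(OAc)2, dppp, CO, MeOH, Et3N, DMF, 60 °C) should give methyl (3R,4S)-6-benzyloxy-3-[(tert-butyldimethylsilyloxy)methyl]-4-(3,4-dimethoxyphenyl)-5-methoxy-3,4-dihydronaphthalene-2-carboxylate F4.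
- Reduction with i-Bu2AlH (CH2Cl2, –78 °C) should give [(3R,4S)-6-benzyloxy-3-[(tert-butyldimethylsilyloxy)methyl]-4-(3,4-dimethoxyphenyl)-5-methoxy-3,4-dihydronaphthalen-2-yl]methanol F5.
- Allylic oxidation with MnO2 (CH2Cl2, rt) comes back to the route at 23.

**Further compounds**
F1 | step 9 | (2R,3S)-5-benzyloxy-2-[(tert-butyldimethylsilyloxy)methyl]-3-(3,4-dimethoxyphenyl)-4-methoxy-1-methylidene-2,3-dihydro-1H-indene | COc1ccc([C@H]2c3c(ccc(OCc4ccccc4)c3OC)C(=C)[C@@H]2CO[Si](C)(C)C(C)(C)C)cc1OC
F2 | step 6 | racemic 5-benzyloxy-3-(3,4-dimethoxyphenyl)-4-methoxy-2,3-dihydro-1H-inden-1-one | COc1ccc(C2c3c(ccc(OCc4ccccc4)c3OC)C(=O)C2)cc1OC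
F3 | step 6 | (1R,3R)-5-benzyloxy-3-(3,4-dimethoxyphenyl)-4-methoxy-2,3-dihydro-1H-inden-1-ol | COc1ccc([C@@H]2c3c(ccc(OCc4ccccc4)c3OC)[C@H](O)C2)cc1OC
F4 | step 11 | methyl (3R,4S)-6-benzyloxy-3-[(tert-butyldimethylsilyloxy)methyl]-4-(3,4-dimethoxyphenyl)-5-methoxy-3,4-dihydronaphthalene-2-carboxylate | COc1ccc([C@H]2c3c(ccc(OCc4ccccc4)c3OC)C=C(C(=O)OC)[C@@H]2CO[Si](C)(C)C(C)(C)C)cc1OC
F5 | step 11 | [(3R,4S)-6-benzyloxy-3-[(tert-butyldimethylsilyloxy)methyl]-4-(3,4-dimethoxyphenyl)-5-methoxy-3,4-dihydronaphthalen-2-yl]methanol | COc1ccc([C@H]2c3c(ccc(OCc4ccccc4)c3OC)C=C(CO)[C@@H]2CO[Si](C)(C)C(C)(C)C)cc1OC
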